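**Retrosynthetic overview**
1. Schizolaenone C (21) comes from its tetrakis(methoxymethyl) ether 20 by acetal solvolysis. Compound 20 is cut through ring C at O1–C2 and C4–C4a into phenol 7 (ring A, geranyl already on the carbon between the two protected oxygens, only O1 free) and the (R)-β-aryl-β-lactone 16 (ring B plus C2–C3–C4 at the carboxylic acid level, C2 stereocentre in place).
2. Enabling feature: ring C is a β-aryloxy ketone whose ether oxygen O1 and acyl-bearing carbon C4a are ortho neighbours on the phloroglucinol-type ring A (C4a is ortho to O1 and O5 and para to O7). C2 is a secondary benzylic carbon whose ring B carries both oxygens meta, so it reacts by SN2 and does not ionise.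
3. In one flask the phenoxide of 7 opens 16 at C2 with inversion (O1–C2, gives 2S), and the carboxylate set free is then acylated onto C4a (C4–C4a). The lactone is a temporary ring and is consumed.
4. Phenol 7: phloroglucinol, bis-MOM ether, TIPS ether, directed metalation and geranylation, desilylation. Lactone 16: methyl 3,5-dihydroxybenzoate, MOM ether, Claisen condensation, asymmetric transfer hydrogenation (sets the configuration), saponification, lactonization with retention.
5. Ring order: rings A and B are bought as arenes; the oxetanone ring is made in step 9 and opened in step 10; ring C is the only ring of the target that is built (step 10).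

Key step: step 10

Remark: the target is taken as the (2S)-flavanone with an (E)-geranyl group at C6; flavanone numbering (O1, C2, C3, C4, C4a, C5 to C8, C8a) is used for these atoms in all precursors, geranyl stands for (2E)-3,7-dimethylocta-2,6-dien-1-yl and MOM for methoxymethyl.

**Step 1**
Reactants: 1 phloroglucinol (benzene-1,3,5-triol)
Product: 2 3,5-bis(methoxymethoxy)phenol
Conditions: MOMCl (2.0 equiv), i-Pr2NEt (2.2 equiv), DMF, 0 °C to rt; chromatography
Reagents that add atoms: chloromethyl methyl ether (MOMCl), COCCl
Why: O-alkylation of a phenol with an α-chloro ether (acetal ether formation) on a threefold symmetric triol is statistical, so the bis-ether should be obtained after chromatographic separation from the mono- and tris-ethers, the mono-ether being resubmitted.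

**Step 2**
Reactants: 2 3,5-bis(methoxymethoxy)phenol
Product: 3 [3,5-bis(methoxymethoxy)phenoxy]tri(propan-2-yl)silane
Conditions: TIPSCl (1.2 equiv), imidazole (2.5 equiv), DMF, rt
Reagents that add atoms: chlorotri(propan-2-yl)silane (TIPSCl), CC(C)[Si](Cl)(C(C)C)C(C)C
Why: silyl ether formation at the one free phenol should be clean and places a bulky, non-coordinating group on the future O1 that shields the two ring positions next to it in the following metalation.

**Step 3**
Reactants: 3 [3,5-bis(methoxymethoxy)phenoxy]tri(propan-2-yl)silane; 4 geranyl bromide, (2E)-1-bromo-3,7-dimethylocta-2,6-diene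
Product: 6 [4-geranyl-3,5-bis(methoxymethoxy)phenoxy]tri(propan-2-yl)silane, via aryllithium 5 (not isolated)
Conditions: n-BuLi (1.1 equiv), THF, 0 °C; CuI (10 mol %), then 4, −78 °C to rt
Reagents that add atoms: none
Why: directed ortho-metalation should take place only at the ring carbon flanked by both OMOM groups (cooperative coordination, the positions beside OTIPS being blocked), and the aryl nucleophile should then displace the primary allylic bromide at its α-carbon (SN2 allylation) with the (E) olefin unchanged.

**Step 4**
Reactants: 6 [4-geranyl-3,5-bis(methoxymethoxy)phenoxy]tri(propan-2-yl)silane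
Product: 7 4-geranyl-3,5-bis(methoxymethoxy)phenol
Conditions: TBAF (1.1 equiv), AcOH (1.1 equiv), THF, 0 °C
Reagents that add atoms: none
Why: buffered fluoride cleavage of the aryl silyl ether (desilylation) should free only the oxygen para to the geranyl group, since acetals and olefins are inert to fluoride.

**Step 5**
Reactants: 8 methyl 3,5-dihydroxybenzoate
Product: 9 methyl 3,5-bis(methoxymethoxy)benzoate
Conditions: MOMCl (2.5 equiv), i-Pr2NEt (3.0 equiv), CH2Cl2, 0 °C to rt
Reagents that add atoms: chloromethyl methyl ether (MOMCl), COCCl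
Why: exhaustive O-alkylation of both phenols with the α-chloro ether (acetal ether formation) has no selectivity issue and should go to completion.

**Step 6**
Reactants: 9 methyl 3,5-bis(methoxymethoxy)benzoate; 10 ethyl acetate
Product: 12 ethyl 3-[3,5-bis(methoxymethoxy)phenyl]-3-oxopropanoate, via lithium enolate of ethyl acetate 11 (not isolated)
Conditions: LiN(SiMe3)2 (2.2 equiv), 10 (1.1 equiv), THF, −78 °C; then 9, −78 to 0 °C; AcOH quench
Reagents that add atoms: none
Why: crossed Claisen condensation of a preformed ester enolate with a non-enolisable benzoate should be driven to completion by deprotonation of the β-keto ester by the second equivalent of base.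

**Step 7**
Reactants: 12 ethyl 3-[3,5-bis(methoxymethoxy)phenyl]-3-oxopropanoate
Product: 13 ethyl (3R)-3-[3,5-bis(methoxymethoxy)phenyl]-3-hydroxypropanoate
Conditions: RuCl[(R,R)-TsDPEN](p-cymene) (1 mol %), HCO2H/Et3N (5:2), EtOAc, rt
Reagents that add atoms: none
Why: Noyori asymmetric transfer hydrogenation of the aryl ketone should set the carbinol stereocenter under catalyst control, the (R,R) complex being expected to give the (R) benzylic alcohol as it does with acetophenone-type ketones, while the buffered formate medium should leave the acetals intact.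

**Step 8**
Reactants: 13 ethyl (3R)-3-[3,5-bis(methoxymethoxy)phenyl]-3-hydroxypropanoate
Product: 14 (3R)-3-[3,5-bis(methoxymethoxy)phenyl]-3-hydroxypropanoic acid
Conditions: LiOH·H2O (1.5 equiv), THF/H2O (3:1), 0 °C; then 1 M HCl to pH 3, 0 °C
Reagents that add atoms: lithium hydroxide, [Li+].[OH-]
Why: ester saponification at low temperature breaks no bond to the stereocenter and should outrun retro-aldol cleavage, and the brief cold acidification to pH 3 should spare the acetals.

**Step 9**
Reactants: 14 (3R)-3-[3,5-bis(methoxymethoxy)phenyl]-3-hydroxypropanoic acid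
Product: 16 (4R)-4-[3,5-bis(methoxymethoxy)phenyl]oxetan-2-one, via carboxylic sulfonic anhydride 15 (not isolated)
Conditions: PhSO2Cl (2.0 equiv), pyridine, 0 °C
Reagents that add atoms: none
Why: β-lactonization by carboxyl activation closes the four-membered ring by attack of the hydroxyl oxygen on the activated acyl carbon (4-exo-trig), so the C–O bond at the stereocenter is not broken and the (R) configuration should be retained.

**Step 10**
Reactants: 7 4-geranyl-3,5-bis(methoxymethoxy)phenol; 16 (4R)-4-[3,5-bis(methoxymethoxy)phenyl]oxetan-2-one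
Product: 20 (2S)-2-[3,5-bis(methoxymethoxy)phenyl]-6-geranyl-5,7-bis(methoxymethoxy)-2,3-dihydro-4H-chromen-4-one, via sodium phenoxide 17 (not isolated), via sodium carboxylate 18 (not isolated), via mixed anhydride 19 (not isolated)
Conditions: one flask: NaH (1.0 equiv), 15-crown-5 (1.0 equiv), THF, 0 °C; 16 (1.05 equiv), 0 °C to rt; then CH2Cl2, (CF3CO)2O (1.1 equiv), −20 to 0 °C; aq NaHCO3
Reagents that add atoms: none
Why: Phenoxide 17 attacks the benzylic carbon C2 of β-lactone 16 in an SN2 reaction with alkyl–oxygen cleavage (the established mode of β-lactone opening by phenoxides), which forms O1–C2 and releases carboxylate 18; trifluoroacetic anhydride then converts 18 into mixed anhydride 19, whose acyl carbon C4 is attacked by ring carbon C4a in an intramolecular Friedel–Crafts acylation, the standard chromanone closure of 3-aryloxypropanoic acids. Ring C thus closes in the second event as a six-membered ring by electrophilic aromatic substitution (6-exo-trig with respect to the acyl C=O). The only stereocenter, C2, is transferred and not created: backside displacement inverts the (R) centre of 16 to (S), and because no β-aryloxy ketone exists while base is present and ring B carries its oxygens meta to C2, neither elimination and re-addition through a chalcone nor benzylic ionisation should erode it. Chemoselectivity in the first event (O- against C-alkylation, alkyl against acyl attack, substitution against elimination) rests on the crown-ether-separated phenoxide, on the reversibility of acyl attack against the irreversibility of carboxylate formation, and on the four-membered ring, which holds the C2–O bond out of alignment with the enolate that an E1cB path would need. In the second event C4a should win over ring B because it is ortho to O1 and O5 and para to O7 and closes a six-membered ring, whereas ring B would have to form an indanone at a carbon activated by two oxygens only, and the single equivalent of CF3CO2H released is tempered by CF3CO2Na and THF at or below 0 °C so that the acetals and the geranyl olefins should survive. The 6-geranyl regiochemistry needs no control in this step, since O1 is the only free oxygen of 7 and the two positions ortho to it are equivalent.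

**Step 11**
Reactants: 20 (2S)-2-[3,5-bis(methoxymethoxy)phenyl]-6-geranyl-5,7-bis(methoxymethoxy)-2,3-dihydro-4H-chromen-4-one
Product: 21 schizolaenone C, (2S)-2-(3,5-dihydroxyphenyl)-6-geranyl-5,7-dihydroxy-2,3-dihydro-4H-chromen-4-one
Conditions: 3 M aq HCl/MeOH (1:10), 40 °C, monitored and stopped at full conversion
Reagents that add atoms: none
Why: acid-catalysed acetal exchange with methanol (MOM ether solvolysis) should remove all four acetals, the one at O5 first because of the neighbouring carbonyl, while the (2S) centre should persist because ring opening of a flavanone to its chalcone is base-promoted and slow in dilute acid at this temperature.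

**Compound list**
1 | phloroglucinol (benzene-1,3,5-triol) | Oc1cc(O)cc(O)c1 | starting material
2 | 3,5-bis(methoxymethoxy)phenol | COCOc1cc(O)cc(OCOC)c1 | intermediate
3 | [3,5-bis(methoxymethoxy)phenoxy]tri(propan-2-yl)silane | COCOc1cc(O[Si](C(C)C)(C(C)C)C(C)C)cc(OCOC)c1 | intermediate
4 | geranyl bromide, (2E)-1-bromo-3,7-dimethylocta-2,6-diene | CC(C)=CCC/C(C)=C/CBr | starting material
5 | {2,6-bis(methoxymethoxy)-4-[tri(propan-2-yl)silyloxy]phenyl}lithium | COCOc1cc(O[Si](C(C)C)(C(C)C)C(C)C)cc(OCOC)c1[Li] | intermediate
6 | {4-[(2E)-3,7-dimethylocta-2,6-dien-1-yl]-3,5-bis(methoxymethoxy)phenoxy}tri(propan-2-yl)silane | CC(C)=CCC/C(C)=C/Cc1c(OCOC)cc(O[Si](C(C)C)(C(C)C)C(C)C)cc1OCOC | intermediate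
7 | 4-[(2E)-3,7-dimethylocta-2,6-dien-1-yl]-3,5-bis(methoxymethoxy)phenol | CC(C)=CCC/C(C)=C/Cc1c(OCOC)cc(O)cc1OCOC | intermediate
8 | methyl 3,5-dihydroxybenzoate | COC(=O)c1cc(O)cc(O)c1 | starting material
9 | methyl 3,5-bis(methoxymethoxy)benzoate | COC(=O)c1cc(OCOC)cc(OCOC)c1 | intermediate
10 | ethyl acetate | CCOC(C)=O | starting material
11 | lithium enolate of ethyl acetate (lithium 1-ethoxyethen-1-olate) | C=C(O[Li])OCC | intermediate
12 | ethyl 3-[3,5-bis(methoxymethoxy)phenyl]-3-oxopropanoate | CCOC(=O)CC(=O)c1cc(OCOC)cc(OCOC)c1 | intermediate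
13 | ethyl (3R)-3-[3,5-bis(methoxymethoxy)phenyl]-3-hydroxypropanoate | CCOC(=O)C[C@@H](O)c1cc(OCOC)cc(OCOC)c1 | intermediate
14 | (3R)-3-[3,5-bis(methoxymethoxy)phenyl]-3-hydroxypropanoic acid | OC(=O)C[C@@H](O)c1cc(OCOC)cc(OCOC)c1 | intermediate
15 | benzenesulfonic (3R)-3-[3,5-bis(methoxymethoxy)phenyl]-3-hydroxypropanoic anhydride | O=C(C[C@@H](O)c1cc(OCOC)cc(OCOC)c1)OS(=O)(=O)c1ccccc1 | intermediate
16 | (4R)-4-[3,5-bis(methoxymethoxy)phenyl]oxetan-2-one | O=C1C[C@H](c2cc(OCOC)cc(OCOC)c2)O1 | intermediate
17 | sodium 4-[(2E)-3,7-dimethylocta-2,6-dien-1-yl]-3,5-bis(methoxymethoxy)phenoxide | CC(C)=CCC/C(C)=C/Cc1c(OCOC)cc([O-])cc1OCOC.[Na+] | intermediate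
18 | sodium (3S)-3-[3,5-bis(methoxymethoxy)phenyl]-3-{4-[(2E)-3,7-dimethylocta-2,6-dien-1-yl]-3,5-bis(methoxymethoxy)phenoxy}propanoate | CC(C)=CCC/C(C)=C/Cc1c(OCOC)cc(O[C@@H](CC(=O)[O-])c2cc(OCOC)cc(OCOC)c2)cc1OCOC.[Na+] | intermediate
19 | (3S)-3-[3,5-bis(methoxymethoxy)phenyl]-3-{4-[(2E)-3,7-dimethylocta-2,6-dien-1-yl]-3,5-bis(methoxymethoxy)phenoxy}propanoic trifluoroacetic anhydride | CC(C)=CCC/C(C)=C/Cc1c(OCOC)cc(O[C@@H](CC(=O)OC(=O)C(F)(F)F)c2cc(OCOC)cc(OCOC)c2)cc1OCOC | intermediate
20 | (2S)-2-[3,5-bis(methoxymethoxy)phenyl]-6-[(2E)-3,7-dimethylocta-2,6-dien-1-yl]-5,7-bis(methoxymethoxy)-2,3-dihydro-4H-chromen-4-one | CC(C)=CCC/C(C)=C/Cc1c(OCOC)cc2c(c1OCOC)C(=O)C[C@@H](c1cc(OCOC)cc(OCOC)c1)O2 | intermediate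
21 | schizolaenone C, (2S)-2-(3,5-dihydroxyphenyl)-6-[(2E)-3,7-dimethylocta-2,6-dien-1-yl]-5,7-dihydroxy-2,3-dihydro-4H-chromen-4-one | CC(C)=CCC/C(C)=C/Cc1c(O)cc2c(c1O)C(=O)C[C@@H](c1cc(O)cc(O)c1)O2 | target

**Step count**
Total step count: 11 (steps 1 to 4 for phenol 7, steps 5 to 9 for lactone 16, steps 10 and 11 in common).
Longest linear sequence: 7 steps (8 → 9 → 12 → 13 → 14 → 16 → 20 → 21, steps 5 to 11).

**Steps most likely to fail**

1. Step 10. In the first event the phenoxide may act as a base on the lactone or attack through carbon instead of oxygen. In the second event the acid set free may strip acetal groups or protonate the geranyl olefins, and acylation may go to ring B or be overtaken by ring trifluoroacetylation. Fallback, which uses neither a lactone opening nor an acidic acylation, sets out from 7 (together with 13) and comes back at 20. Bromination of 7 with NBS (CH2Cl2, −78 °C) ortho to the free hydroxyl should give 2-bromo-4-geranyl-3,5-bis(methoxymethoxy)phenol F1. Mitsunobu etherification of F1 with the (R) alcohol 13 (PPh3, DIAD, toluene, 0 °C to rt) should give, with inversion, ethyl (3S)-3-[2-bromo-4-geranyl-3,5-bis(methoxymethoxy)phenoxy]-3-[3,5-bis(methoxymethoxy)phenyl]propanoate F2. Aminolysis with Me2AlN(OMe)Me (from AlMe3 and MeNHOMe·HCl, CH2Cl2, 0 °C) should give the Weinreb amide F3. Bromine–lithium exchange with t-BuLi (2.1 equiv, THF, −100 °C) should give the aryllithium F4, which closes ring C by Parham cyclization onto the amide and should give 20 after a cold AcOH quench.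

2. Step 9. The β-aryl-β-lactone may lose carbon dioxide or oligomerise during formation and isolation, and sulfonylation may occur at the benzylic hydroxyl instead of the carboxylate. Fallback, which avoids the lactone altogether, sets out from 13 (together with 7) and comes back at 18. Mitsunobu etherification of 7 with 13 (PPh3, DIAD, toluene, 0 °C to rt) should give, with inversion, ethyl (3S)-3-[3,5-bis(methoxymethoxy)phenyl]-3-[4-geranyl-3,5-bis(methoxymethoxy)phenoxy]propanoate F5. Saponification with NaOH (1.0 equiv, THF/H2O, 0 °C) and azeotropic drying should give sodium carboxylate 18, which enters the second stage of step 10 ((CF3CO)2O, CH2Cl2, −20 to 0 °C).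

3. Step 11. The protic acid may induce cyclisation of the geranyl chain onto the neighbouring freed phenols, or ring opening and reclosure of ring C with erosion of the C2 configuration. Fallback, which replaces protic solvolysis by silyl transfer, sets out from 20 and comes back at 21. TMSOTf and 2,2'-bipyridyl (MeCN, 0 °C) should exchange the four aryl methoxymethyl ethers for trimethylsilyl ethers and give (2S)-2-[3,5-bis(trimethylsilyloxy)phenyl]-6-geranyl-5,7-bis(trimethylsilyloxy)-2,3-dihydro-4H-chromen-4-one F6. Addition of water at rt should then hydrolyse the aryl silyl ethers to 21.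

**Further compounds**
F1 | step 10 | 2-bromo-4-[(2E)-3,7-dimethylocta-2,6-dien-1-yl]-3,5-bis(methoxymethoxy)phenol | CC(C)=CCC/C(C)=C/Cc1c(OCOC)cc(O)c(Br)c1OCOC
F2 | step 10 | ethyl (3S)-3-{2-bromo-4-[(2E)-3,7-dimethylocta-2,6-dien-1-yl]-3,5-bis(methoxymethoxy)phenoxy}-3-[3,5-bis(methoxymethoxy)phenyl]propanoate | CC(C)=CCC/C(C)=C/Cc1c(OCOC)cc(O[C@@H](CC(=O)OCC)c2cc(OCOC)cc(OCOC)c2)c(Br)c1OCOC
F3 | step 10 | (3S)-3-{2-bromo-4-[(2E)-3,7-dimethylocta-2,6-dien-1-yl]-3,5-bis(methoxymethoxy)phenoxy}-3-[3,5-bis(methoxymethoxy)phenyl]-N-methoxy-N-methylpropanamide | CC(C)=CCC/C(C)=C/Cc1c(OCOC)cc(O[C@@H](CC(=O)N(C)OC)c2cc(OCOC)cc(OCOC)c2)c(Br)c1OCOC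
F4 | step 10 | aryllithium from F3 by bromine–lithium exchange | CC(C)=CCC/C(C)=C/Cc1c(OCOC)cc(O[C@@H](CC(=O)N(C)OC)c2cc(OCOC)cc(OCOC)c2)c([Li])c1OCOC
F5 | step 9 | ethyl (3S)-3-[3,5-bis(methoxymethoxy)phenyl]-3-{4-[(2E)-3,7-dimethylocta-2,6-dien-1-yl]-3,5-bis(methoxymethoxy)phenoxy}propanoate | CC(C)=CCC/C(C)=C/Cc1c(OCOC)cc(O[C@@H](CC(=O)OCC)c2cc(OCOC)cc(OCOC)c2)cc1OCOC
F6 | step 11 | (2S)-2-[3,5-bis(trimethylsilyloxy)phenyl]-6-[(2E)-3,7-dimethylocta-2,6-dien-1-yl]-5,7-bis(trimethylsilyloxy)-2,3-dihydro-4H-chromen-4-one | CC(C)=CCC/C(C)=C/Cc1c(O[Si](C)(C)C)cc2c(c1O[Si](C)(C)C)C(=O)C[C@@H](c1cc(O[Si](C)(C)C)cc(O[Si](C)(C)C)c1)O2
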